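**Strategy.** Numbering: target as spiro[5.5]undecane; ring B C1–C5 (C2 Cl, C3 Br/CH3), spiro C6, ring A C7–C11 (C7 gem-dimethyl, C8 Br, C11 methylidene). Ring A is built first, by stereospecific bromonium cyclisation, as a 2-formyl ketone in which C6 lies between the C11 carbonyl and the formyl carbon C1. The key step is a Robinson-type spiroannulation with methyl vinyl ketone: Michael addition at C6 (trans to the C8 bromine, relayed by the C7 methyls) forms C5–C6, and aldol condensation joins C2 to C1. One operation makes ring B, the quaternary spiro carbon and an enone whose carbonyl marks C3, 1,4 to C6. The halogens follow by epoxide opening, bromonium capture and a 1,2-dihalide shift.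

Key step: step 5

Remark: atom labels C1–C11 in the text follow the target numbering above (locants inside a compound name belong to that name); 6 is written as the keto aldehyde but should exist mainly as its hydroxymethylene enol; the ligand antipode in step 1 is the one that delivers the (R)-bromide.

Step 1
Reactants: 1 3-methylbut-2-en-1-ol (prenol)
Product: 2 (2R)-2-bromo-3-chloro-3-methylbutan-1-ol
Conditions: NBS, ClTi(OiPr)3, 2,4-di-tert-butyl-6-{[(2-hydroxy-1,2,2-triphenylethyl)imino]methyl}phenol (20 mol%), hexanes, −20 °C
Reagents that add atoms: N-bromosuccinimide O=C1CCC(=O)N1Br; chlorotitanium triisopropoxide CC(C)O[Ti](Cl)(OC(C)C)OC(C)C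
Why: Titanium-mediated catalytic enantioselective bromochlorination of an allylic alcohol: the bound alkoxide directs bromonium formation to one alkene face and chloride is delivered anti to the distal tertiary carbon, so the chiral ligand should set the CHBr centre.

Step 2
Reactants: 2 (2R)-2-bromo-3-chloro-3-methylbutan-1-ol
Product: 3 (2R)-2-bromo-3-chloro-3-methylbutyl trifluoromethanesulfonate
Conditions: Tf2O, 2,6-lutidine, CH2Cl2, −78 °C
Reagents that add atoms: trifluoromethanesulfonic anhydride O=S(=O)(OS(=O)(=O)C(F)(F)F)C(F)(F)F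
Why: O-Sulfonylation of the primary alcohol at low temperature activates it for SN2 displacement without touching the halogenated carbons.

Step 3
Reactants: 3 (2R)-2-bromo-3-chloro-3-methylbutyl trifluoromethanesulfonate; 4 (E)-4-methoxybut-3-en-2-one
Product: 5 (1E,6R)-6-bromo-7-chloro-1-methoxy-7-methyloct-1-en-3-one
Conditions: 4, LiN(iPr)2, THF, −78 °C; then 3, −78 → −40 °C
Reagents that add atoms: none
Why: Kinetic α′-deprotonation of the vinylogous ester and SN2 alkylation of the lithium enolate by the primary triflate should be faster at −78 °C than elimination of the halides, and the CHBr centre is not involved.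

Step 4
Reactants: 5 (1E,6R)-6-bromo-7-chloro-1-methoxy-7-methyloct-1-en-3-one
Product: 6 (3R)-3-bromo-2,2-dimethyl-6-oxocyclohexane-1-carbaldehyde
Conditions: (CF3)2CHOH, 23 °C; then H2O, NaHCO3 work-up
Reagents that add atoms: water O
Why: Solvolytic bromonium (cation–olefin) cyclisation: the vicinal bromine assists ionisation of the tertiary chloride, the nucleophilic α-carbon of the β-methoxy enone attacks the tertiary carbon of the enantiopure bromonium ion to close ring A (the C8–Br bond is never broken, so its configuration is kept), and hydrolysis of the oxocarbenium ion gives the formyl ketone.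

Step 5
Reactants: 6 (3R)-3-bromo-2,2-dimethyl-6-oxocyclohexane-1-carbaldehyde; 7 but-3-en-2-one (methyl vinyl ketone)
Product: 9 spiro enedione (4R,6R)-4-bromo-5,5-dimethylspiro[5.5]undec-7-ene-1,9-dione, via Michael adduct 8 (not isolated)
Conditions: 7 (1.5 equiv), Et3N (0.2 equiv), THF, 0 °C → rt; then p-TsOH·H2O (0.1 equiv), toluene, 80 °C, Dean–Stark
Reagents that add atoms: none
Why: Et3N forms the stabilised enolate of the 2-formyl ketone, which adds through C6 to the β-carbon of methyl vinyl ketone (Michael addition, new C5–C6 bond) to give 8, and acid then closes ring B by intramolecular aldol condensation of the methyl ketone carbon C2 onto the formyl carbon C1. The closest known reaction type is the Robinson-type spiroannulation of 2-formylcycloalkanones with methyl vinyl ketone. Ring B closes in a 6-(enolendo)-exo-trig aldol step that dehydration to the conjugated enone makes irreversible. The only new stereocentre, C6, is set in the Michael step: with the C8 bromine equatorial, the pseudoaxial C7 methyl blocks one face of the planar enolate carbon, so the enone should add anti to that methyl and trans to bromine, leaving the formyl group cis to bromine. The step needs aldol closure on the aldehyde and not on the ring ketone, which the higher electrophilicity of the aldehyde and the non-nucleophilic acid (no retro-Claisen loss of the formyl group) should secure.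

Step 6
Reactants: 9 (4R,6R)-4-bromo-5,5-dimethylspiro[5.5]undec-7-ene-1,9-dione
Product: 10 (4R,6R)-4-bromo-5,5-dimethyl-1-oxospiro[5.5]undec-8-en-9-yl trifluoromethanesulfonate
Conditions: LiBH(sBu)3 (1.05 equiv), THF, −78 °C; then PhNTf2, −78 → 0 °C
Reagents that add atoms: N-phenylbis(trifluoromethanesulfonimide) O=S(=O)(N(c1ccccc1)S(=O)(=O)C(F)(F)F)C(F)(F)F
Why: Conjugate reduction with enolate triflation: the bulky borohydride should add hydride to C1 of the enone and leave the neopentyl ring A ketone alone, and the regiodefined C3 enolate is trapped on oxygen.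

Step 7
Reactants: 10 (4R,6R)-4-bromo-5,5-dimethyl-1-oxospiro[5.5]undec-8-en-9-yl trifluoromethanesulfonate
Product: 11 (4R,6R)-4-bromo-5,5,9-trimethylspiro[5.5]undec-8-en-1-one
Conditions: MeZnCl, Pd(PPh3)4 (5 mol%), THF, 50 °C
Reagents that add atoms: methylzinc chloride C[Zn]Cl
Why: Negishi cross-coupling of the alkenyl triflate installs the C3 methyl group and fixes the ring B double bond at C2=C3, while the ketone and the unactivated secondary bromide are inert to the organozinc and to the catalyst.

Step 8
Reactants: 11 (4R,6R)-4-bromo-5,5,9-trimethylspiro[5.5]undec-8-en-1-one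
Product: 12 (6S,8R)-8-bromo-3,7,7-trimethyl-11-methylidenespiro[5.5]undec-2-ene
Conditions: Zn, CH2Br2, TiCl4, THF/CH2Cl2, 0 → 23 °C
Reagents that add atoms: dibromomethane BrCBr
Why: Takai–Lombardo methylenation converts the hindered, enolisable C11 ketone into the methylidene group without base, so the bromide should not be eliminated (the spiro descriptor changes from R to S only because the CIP priorities change).

Step 9
Reactants: 12 (6S,8R)-8-bromo-3,7,7-trimethyl-11-methylidenespiro[5.5]undec-2-ene
Product: 13 (2S,3R,6S,8R)-8-bromo-2,3-epoxy-3,7,7-trimethyl-11-methylidenespiro[5.5]undecane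
Conditions: mCPBA (1.0 equiv), CH2Cl2, −20 → 0 °C
Reagents that add atoms: 3-chloroperoxybenzoic acid O=C(OO)c1cccc(Cl)c1
Why: Prilezhaev epoxidation should take the electron-rich trisubstituted ring B alkene before the hindered 1,1-disubstituted methylidene, from the face anti to the pseudoaxial C11 substituent of the spiro carbon (the face cis to C7), which sets C2 and C3.

Step 10
Reactants: 13 (2S,3R,6S,8R)-8-bromo-2,3-epoxy-3,7,7-trimethyl-11-methylidenespiro[5.5]undecane
Product: 14 (2R,3R,6S,8R)-2,8-dibromo-3,7,7-trimethyl-11-methylidenespiro[5.5]undecan-3-ol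
Conditions: LiBr, AcOH, THF, 23 °C
Reagents that add atoms: lithium bromide [Li+].[Br-]
Why: Trans-diaxial (Fürst–Plattner) SN2 opening of the epoxide by bromide at the secondary carbon C2 inverts C2 and keeps the tertiary C3–O bond, placing bromine on the ring B face opposite to the former epoxide oxygen.

Step 11
Reactants: 14 (2R,3R,6S,8R)-2,8-dibromo-3,7,7-trimethyl-11-methylidenespiro[5.5]undecan-3-ol
Product: 16 obtusane, via diaxial bromochloride 15 (not isolated)
Conditions: SOCl2 (1.1 equiv), 2,6-lutidine (1.2 equiv), CH2Cl2, −40 → 0 °C; then solvent change to PhCl, 80–100 °C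
Reagents that add atoms: thionyl chloride O=S(Cl)Cl
Why: The tertiary chlorosulfite should ionise with anchimeric assistance from the antiperiplanar C2 bromine and chloride should open the bromonium ion at C3 with overall retention to give 15; heating then brings about the diaxial-to-diequatorial 1,2-interchange of vicinal halogens (dyotropic rearrangement, Br from C2 to C3 and Cl from C3 to C2, each on its own face, both centres inverted), which relief of the 1,3-diaxial C2–Br/C11 interaction should drive.

**Compound list**
1 | 3-methylbut-2-en-1-ol (prenol) | CC(C)=CCO | starting material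
2 | (2R)-2-bromo-3-chloro-3-methylbutan-1-ol | OC[C@@H](Br)C(C)(C)Cl | intermediate
3 | (2R)-2-bromo-3-chloro-3-methylbutyl trifluoromethanesulfonate | O=S(=O)(OC[C@@H](Br)C(C)(C)Cl)C(F)(F)F | intermediate
4 | (E)-4-methoxybut-3-en-2-one | CO/C=C/C(C)=O | starting material
5 | (1E,6R)-6-bromo-7-chloro-1-methoxy-7-methyloct-1-en-3-one | CO/C=C/C(=O)CC[C@@H](Br)C(C)(C)Cl | intermediate
6 | (3R)-3-bromo-2,2-dimethyl-6-oxocyclohexane-1-carbaldehyde (C1 enolised, configuration not defined) | O=CC1C(=O)CC[C@@H](Br)C1(C)C | intermediate
7 | but-3-en-2-one (methyl vinyl ketone) | CC(=O)C=C | starting material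
8 | (1S,3R)-3-bromo-2,2-dimethyl-6-oxo-1-(3-oxobutyl)cyclohexane-1-carbaldehyde (Michael adduct) | O=C1CC[C@@H](Br)C(C)(C)[C@]1(C=O)CCC(C)=O | intermediate
9 | (4R,6R)-4-bromo-5,5-dimethylspiro[5.5]undec-7-ene-1,9-dione | O=C1CC[C@@H](Br)C(C)(C)[C@]12CCC(=O)C=C2 | intermediate
10 | (4R,6R)-4-bromo-5,5-dimethyl-1-oxospiro[5.5]undec-8-en-9-yl trifluoromethanesulfonate | O=C1CC[C@@H](Br)C(C)(C)[C@]12CCC(OS(=O)(=O)C(F)(F)F)=CC2 | intermediate
11 | (4R,6R)-4-bromo-5,5,9-trimethylspiro[5.5]undec-8-en-1-one | O=C1CC[C@@H](Br)C(C)(C)[C@]12CCC(C)=CC2 | intermediate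
12 | (6S,8R)-8-bromo-3,7,7-trimethyl-11-methylidenespiro[5.5]undec-2-ene | C=C1CC[C@@H](Br)C(C)(C)[C@]12CCC(C)=CC2 | intermediate
13 | (2S,3R,6S,8R)-8-bromo-2,3-epoxy-3,7,7-trimethyl-11-methylidenespiro[5.5]undecane (oxygen cis to C7) | C=C1CC[C@@H](Br)C(C)(C)[C@]12CC[C@@]3(C)O[C@H]3C2 | intermediate
14 | (2R,3R,6S,8R)-2,8-dibromo-3,7,7-trimethyl-11-methylidenespiro[5.5]undecan-3-ol | C=C1CC[C@@H](Br)C(C)(C)[C@]12CC[C@@](C)(O)[C@H](Br)C2 | intermediate
15 | (2R,3R,6S,8R)-2,8-dibromo-3-chloro-3,7,7-trimethyl-11-methylidenespiro[5.5]undecane (diaxial bromochloride) | C=C1CC[C@@H](Br)C(C)(C)[C@]12CC[C@@](C)(Cl)[C@H](Br)C2 | intermediate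
16 | obtusane, (2S,3S,6S,8R)-3,8-dibromo-2-chloro-3,7,7-trimethyl-11-methylidenespiro[5.5]undecane | C=C1CC[C@@H](Br)C(C)(C)[C@]12CC[C@](C)(Br)[C@@H](Cl)C2 | target

**Total step count:** 11. **Longest linear sequence:** 11 steps (from 1).

**Steps most likely to fail**

Step 11. The chlorosulfite or the bromonium ion may lose a proton instead of capturing chloride, the diaxial/diequatorial equilibrium may stop short of the target, and the tertiary halide may lose HX on heating. Fallback from 12 back to 16, which makes the tertiary bromide kinetically and not by equilibration. NBS in aqueous acetone should form the bromonium ion on the open ring B face (anti to C11) with water entering at C3, giving (2S,3S,6S,8R)-2,8-dibromo-3,7,7-trimethyl-11-methylidenespiro[5.5]undecan-3-ol F5. K2CO3 in MeOH closes this to the epoxide on the C11 face, (2R,3S,6S,8R)-8-bromo-2,3-epoxy-3,7,7-trimethyl-11-methylidenespiro[5.5]undecane F6 (the regioisomeric bromohydrin from the same bromonium ion closes to the same epoxide). HCl in Et2O at −40 °C opens F6 trans-diaxially at tertiary C3 to (2R,3R,6S,8R)-8-bromo-3-chloro-3,7,7-trimethyl-11-methylidenespiro[5.5]undecan-2-ol F7. Tf2O with 2,6-di-tert-butylpyridine, then Bu4NBr, lets the antiperiplanar chlorine bridge as the triflate leaves; bromide opens the chloronium ion at the tertiary carbon and the chlorine ends on C2, which is 16.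

Step 4. The carbonyl oxygen may capture the bromonium ion (O-cyclisation to a dihydropyran), the solvent may intercept the cation, and some enantiopurity may be lost. Fallback from 3 back to 6 with a chelated β-keto ester as the terminating nucleophile. The dianion of methyl acetoacetate (NaH, then nBuLi, THF, 0 °C) is alkylated by 3 to methyl (6R)-6-bromo-7-chloro-7-methyl-3-oxooctanoate F1. The same solvolytic cyclisation in (CF3)2CHOH gives methyl (3R)-3-bromo-2,2-dimethyl-6-oxocyclohexane-1-carboxylate F2. Its sodium enolate (NaH) protects the ketone while LiAlH4 reduces the ester to (4R)-4-bromo-2-(hydroxymethyl)-3,3-dimethylcyclohexan-1-one F3, and Dess–Martin oxidation returns to 6.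

Step 5. The formyl group may be lost by retro-Claisen cleavage, the aldol may close onto the ring ketone (fused Robinson product), dehydration may be incomplete, and the Michael step may show poor facial selectivity. Fallback from 6 back to 9 with ring closure by olefination instead of aldol condensation. Et3N-catalysed Michael addition of 6 to dimethyl (2-oxobut-3-en-1-yl)phosphonate gives dimethyl {4-[(1S,3R)-3-bromo-1-formyl-2,2-dimethyl-6-oxocyclohexyl]-2-oxobutyl}phosphonate F4. An intramolecular Horner–Wadsworth–Emmons reaction (LiCl, DBU, MeCN) then closes ring B irreversibly on the aldehyde to give 9; a minor C6 epimer would be removed at this crystalline stage.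

**Further compounds**
F1 | step 4 | methyl (6R)-6-bromo-7-chloro-7-methyl-3-oxooctanoate | COC(=O)CC(=O)CC[C@@H](Br)C(C)(C)Cl
F2 | step 4 | methyl (3R)-3-bromo-2,2-dimethyl-6-oxocyclohexane-1-carboxylate | COC(=O)C1C(=O)CC[C@@H](Br)C1(C)C
F3 | step 4 | (4R)-4-bromo-2-(hydroxymethyl)-3,3-dimethylcyclohexan-1-one | OCC1C(=O)CC[C@@H](Br)C1(C)C
F4 | step 5 | dimethyl {4-[(1S,3R)-3-bromo-1-formyl-2,2-dimethyl-6-oxocyclohexyl]-2-oxobutyl}phosphonate | O=C1CC[C@@H](Br)C(C)(C)[C@]1(C=O)CCC(=O)CP(=O)(OC)OC
F5 | step 11 | (2S,3S,6S,8R)-2,8-dibromo-3,7,7-trimethyl-11-methylidenespiro[5.5]undecan-3-ol | C=C1CC[C@@H](Br)C(C)(C)[C@]12CC[C@](C)(O)[C@@H](Br)C2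
F6 | step 11 | (2R,3S,6S,8R)-8-bromo-2,3-epoxy-3,7,7-trimethyl-11-methylidenespiro[5.5]undecane | C=C1CC[C@@H](Br)C(C)(C)[C@]12CC[C@]3(C)O[C@@H]3C2
F7 | step 11 | (2R,3R,6S,8R)-8-bromo-3-chloro-3,7,7-trimethyl-11-methylidenespiro[5.5]undecan-2-ol | C=C1CC[C@@H](Br)C(C)(C)[C@]12CC[C@@](C)(Cl)[C@H](O)C2
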